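**Plan**

- Retrosynthesis (labdane numbering): the two acetyl C–O bonds are cut first, then C17–O, then C9–H together with the position of the ring B alkene (back to a C8–C9 enone). Next come C9–C11 (an (E)-C6 alkyllithium onto a C9 ketone), one C4–methyl bond, C2–O, the ring A bond C2–C3, and last C10–C1 and C10–C20.
- Forward: ring B is bought as (R)-carvone. C20 and the two-carbon arm C1–C2 are attached at C10, ring A is closed by a carbonyl-ene reaction and trimmed to the gem-dimethyl level, the side chain is joined at C9, and ring B is then adjusted.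
- Enabling feature: ring B (C5–C10) with its C7–C8 alkene, C17 on C8 and C4 on C5 is the carvone skeleton with C9 as the ketone. The isopropenyl group on C5 (C3, C4, one C4 methyl) and an acetaldehyde arm on C10 (C1, C2) therefore sit on neighbouring carbons and can close ring A through C2–C3.
- Stereochemistry: C5 is the carvone stereocentre; C10 comes from enolate alkylation anti to the isopropenyl group, and the trans ring fusion follows from these two. C9 is set by hydrogen delivery from a 7α-diazene to the α-face, and the 13E alkene by syn-carboalumination of an alkyne.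

Key step: step 5

Assumption: the carbinol centres made in step 5 (C2) and step 13 (C9) are removed again, so the epimer expected to predominate is drawn for 12 and 26; compounds 4, 8 and 15 are epimer mixtures at a centre that is erased later and carry no descriptor there. Labdane names imply 5α-H, 9α-H and 10β-methyl.

**Route**

Step 1
Reactants: 1 (R)-(−)-carvone; 2 iodomethane
Product: 4 (5R)-6-methylcarvone (C6 epimers), via lithium dienolate 3 (not isolated)
Conditions: LiN(iPr)2, THF, −78 °C; MeI, −78 → 0 °C
Reagents that add atoms: iodomethane 2, CI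
Why: Kinetic deprotonation at the α′-carbon (carvone C6, the future C10) gives the cross-conjugated enolate, and its C-methylation is a standard enolate alkylation whose epimer ratio is irrelevant because the centre is planarised again in step 2.

Step 2
Reactants: 4 (5R)-6-methylcarvone; 5 tert-butyl bromoacetate
Product: 7 tert-butyl 2-[(1S,6S)-1,3-dimethyl-2-oxo-6-(prop-1-en-2-yl)cyclohex-3-en-1-yl]acetate, via lithium enolate 6 (not isolated)
Conditions: LiN(iPr)2, THF, −78 → 0 °C; BrCH2CO2t-Bu, DMPU, −78 °C → rt
Reagents that add atoms: tert-butyl bromoacetate 5, CC(C)(C)OC(=O)CBr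
Why: Enolate alkylation in which the tetrasubstituted enolate is attacked axially on the face anti to the neighbouring isopropenyl group (held pseudoaxial by allylic strain with the enolate methyl), so the quaternary centre C10 should form with the acetate arm trans and the methyl cis to the isopropenyl group.

Step 3
Reactants: 7 keto ester
Product: 8 2-[(1S,6S)-2-hydroxy-1,3-dimethyl-6-(prop-1-en-2-yl)cyclohex-3-en-1-yl]ethan-1-ol (carbinol epimers)
Conditions: LiAlH4, THF, 0 °C → rt
Reagents that add atoms: none
Why: Hydride reduction takes the tert-butyl ester to the primary alcohol and the enone by 1,2-addition to the allylic alcohol, which removes the need to tell the two carbonyl groups apart.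

Step 4
Reactants: 8 diol
Product: 10 2-[(1S,6S)-1,3-dimethyl-2-oxo-6-(prop-1-en-2-yl)cyclohex-3-en-1-yl]acetaldehyde, via bis-alkoxysulfonium dichloride 9 (not isolated)
Conditions: (COCl)2, DMSO, CH2Cl2, −78 °C; Et3N, −78 → 0 °C
Reagents that add atoms: none
Why: Swern oxidation activates both hydroxyl groups as alkoxysulfonium ions before base is added, so the hydroxy aldehyde cannot close to a lactol and be over-oxidised to a lactone, and enone and aldehyde are released together.

Step 5
Reactants: 10 keto aldehyde
Product: 12 (4aS,7R,8aS)-7-hydroxy-2,8a-dimethyl-5-methylidene-4a,5,6,7,8,8a-hexahydronaphthalen-1(4H)-one, via chloro(methyl)aluminium alkoxide 11 (not isolated)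
Conditions: Me2AlCl (2 equiv), CH2Cl2, −78 → 0 °C; aq. NaHCO3
Reagents that add atoms: none
Why: Me2AlCl binds the aldehyde oxygen, the terminal CH2 of the isopropenyl group attacks C2 while a hydrogen of the isopropenyl methyl passes to oxygen through a six-membered ene transition state, and the aluminium-bound alcohol then loses methane to give alkoxide 11, which protects the product from ionisation. The closest known reaction is the Me2AlCl-promoted type 2 carbonyl-ene cyclisation of aldehydes onto 1,1-disubstituted alkenes to 3-methylenecyclohexanols. Ring A closes as a six-membered ring by C2–C3 bond formation, endo with respect to the alkene (both alkene carbons end up in the ring) and exo with respect to the carbonyl, because the tether sits on the central carbon of the ene unit. The one new stereocentre, C2, is controlled by the chair transition state: the oxygen must lie axial to reach the methyl hydrogen, so the 2β-alcohol (cis to C20) is expected, and any 2α-epimer from a boat-like array serves equally because C2 is deoxygenated in steps 6 and 7. The step needs chemoselectivity for the aldehyde over the hindered conjugated C9 ketone, which the higher enophilicity of the aldehyde secures, and a trans ring fusion, which is fixed beforehand because the arm on C10 and the isopropenyl group on C5 are trans on ring B and can only bridge to a trans-decalin. The exocyclic methylene left at C4 is the handle for the second methyl group.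

Step 6
Reactants: 12 ene alcohol
Product: 13 2β-O-(imidazol-1-ylthiocarbonyl) derivative of 12
Conditions: 1,1′-thiocarbonyldiimidazole, DMAP (cat.), ClCH2CH2Cl, 70 °C
Reagents that add atoms: 1,1′-thiocarbonyldiimidazole, S=C(n1ccnc1)n1ccnc1
Why: Thioacylation of the secondary alcohol is the first half of a Barton–McCombie deoxygenation; DMAP and heat make up for the axial position of the hydroxyl, and no base strong enough to deprotonate the enone is present.

Step 7
Reactants: 13 thionocarbamate
Product: 14 (4aS,8aS)-2,8a-dimethyl-5-methylidene-4a,5,6,7,8,8a-hexahydronaphthalen-1(4H)-one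
Conditions: Bu3SnH, AIBN (cat.), toluene, 100 °C
Reagents that add atoms: none
Why: Barton–McCombie deoxygenation, in which the stannyl radical adds to sulfur, the C2–O bond fragments and the secondary C2 radical is reduced by Bu3SnH; the homoallylic radical can only equilibrate with a cyclopropylcarbinyl radical that reopens to itself, so the exocyclic alkene and the enone should survive.

Step 8
Reactants: 14 methylidene enone
Product: 17 (4aS,8aS)-2,5,5,8a-tetramethyl-4a,5,6,7,8,8a-hexahydronaphthalen-1(4H)-one, via N′-alkyl sulfonohydrazide 15 (not isolated), via alkyl diazene 16 (not isolated)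
Conditions: Fe(acac)3, PhSiH3, CH2=NNHSO2C8H17, THF/MeOH, rt; then MeOH, 60 °C
Reagents that add atoms: formaldehyde octane-1-sulfonylhydrazone, C=NNS(=O)(=O)CCCCCCCC
Why: Metal-hydride hydrogen atom transfer hydromethylation puts a hydrogen on the terminal CH2 of the electron-rich 1,1-disubstituted alkene, the tertiary C4 radical adds to the hydrazone carbon, and warming hydrazide 15 in methanol expels sulfinic acid and then dinitrogen from diazene 16 to leave the second methyl; the electron-poor ring alkene is a poor hydrogen-atom acceptor and C4 is no longer a stereocentre.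

Step 9
Reactants: 18 tert-butyl(but-3-yn-1-yloxy)dimethylsilane
Product: 21 (E)-5-[(tert-butyldimethylsilyl)oxy]-3-methylpent-2-en-1-ol, via dimethyl alkenylalane 19 (not isolated), via lithium alkenyl alanate 20 (not isolated)
Conditions: Me3Al, Cp2ZrCl2 (cat.), CH2Cl2, 0 °C → rt; n-BuLi, THF, −78 °C; (CH2O)n, −78 °C → rt
Reagents that add atoms: trimethylaluminium, C[Al](C)C; formaldehyde (as paraformaldehyde), C=O
Why: Negishi zirconium-catalysed carboalumination adds methyl and aluminium syn across the terminal alkyne with methyl on the internal carbon, and alanate 20 is hydroxymethylated with retention, which fixes the 13E geometry.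

Step 10
Reactants: 21 allylic alcohol
Product: 22 (E)-1-[(tert-butyldiphenylsilyl)oxy]-5-[(tert-butyldimethylsilyl)oxy]-3-methylpent-2-ene
Conditions: t-BuPh2SiCl, imidazole, DMF, rt
Reagents that add atoms: tert-butyl(chloro)diphenylsilane, CC(C)(C)[Si](Cl)(c1ccccc1)c1ccccc1
Why: Routine silylation of a primary allylic alcohol; the TBDPS ether is chosen to outlast the acid of step 11 and the lithium, chromium, hydride and selenium reagents used later.

Step 11
Reactants: 22 bis-silyl ether
Product: 23 (E)-5-[(tert-butyldiphenylsilyl)oxy]-3-methylpent-3-en-1-ol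
Conditions: PPTS, EtOH, 40 °C
Reagents that add atoms: none
Why: Acid-catalysed solvolysis cleaves a primary TBS ether much faster than a primary TBDPS ether, a standard selective desilylation.

Step 12
Reactants: 23 homoallylic alcohol
Product: 24 (E)-tert-butyl[(5-iodo-3-methylpent-2-en-1-yl)oxy]diphenylsilane
Conditions: I2, PPh3, imidazole, CH2Cl2, 0 °C → rt
Reagents that add atoms: iodine, II
Why: Appel-type iodination converts the primary alcohol into the iodide by SN2 displacement of the oxyphosphonium group without touching the alkene geometry.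

Step 13
Reactants: 24 iodide; 17 enone
Product: 26 (13E)-15-[(tert-butyldiphenylsilyl)oxy]labda-7,13-dien-9-ol (drawn 9β-OH with the side chain α), via alkyllithium 25 (not isolated)
Conditions: 24, t-BuLi (2.1 equiv), Et2O/pentane, −78 °C; then 17, Et2O, −78 → 0 °C
Reagents that add atoms: iodide 24, ICC/C(C)=C/CO[Si](c1ccccc1)(c1ccccc1)C(C)(C)C
Why: Lithium–iodine exchange gives primary alkyllithium 25, which adds 1,2 to the C9 carbonyl of an enone that cannot be enolised at an α-carbon (C10 is quaternary, C8 is vinylic); attack is expected anti to the angular methyl, but C9 is flattened again in step 14.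

Step 14
Reactants: 26 tertiary allylic alcohol
Product: 27 (13E)-15-[(tert-butyldiphenylsilyl)oxy]labda-8,13-dien-7-one
Conditions: pyridinium chlorochromate [C5H5NH][CrO3Cl], 4 Å molecular sieves, CH2Cl2, rt
Reagents that add atoms: pyridinium chlorochromate, [O-][Cr](=O)(=O)Cl.c1cc[nH+]cc1
Why: Babler–Dauben oxidative transposition, in which hexavalent chromium esterifies the tertiary allylic alcohol, the chromate shifts [3,3] to C7 and is oxidised there, giving the enone with the side chain on C9 and oxygen on C7.

Step 15
Reactants: 27 transposed enone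
Product: 28 (13E)-15-[(tert-butyldiphenylsilyl)oxy]labda-8,13-dien-7β-ol
Conditions: NaBH4, CeCl3·7H2O, MeOH, −20 °C
Reagents that add atoms: none
Why: Luche 1,2-reduction, with hydride adding to C7 axially from the α-face, which is also the face away from the β-axial C10 methyl that overhangs the ring, so the pseudo-equatorial 7β-alcohol is expected.

Step 16
Reactants: 28 allylic alcohol
Product: 31 tert-butyl{[(13E)-labda-7,13-dien-15-yl]oxy}diphenylsilane, via N-allyl sulfonylhydrazine 29 (not isolated), via allylic diazene 30 (not isolated)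
Conditions: 2-O2NC6H4SO2NHNH2, PPh3, DEAD, THF, −30 °C; then 23 °C
Reagents that add atoms: none
Why: Reductive 1,3-transposition through an allylic diazene: Mitsunobu displacement by the sulfonyl hydrazide inverts C7 to the 7α-hydrazine 29, loss of 2-nitrobenzenesulfinic acid on warming gives 7α-diazene 30, and its retro-ene loss of N2 delivers hydrogen suprafacially to the α-face of C9 while the alkene moves to C7–C8, which sets 9α-H with the side chain β and equatorial.

Step 17
Reactants: 31 labda-7,13-diene silyl ether
Product: 32 (13E)-15-[(tert-butyldiphenylsilyl)oxy]labda-7,13-dien-17-ol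
Conditions: SeO2 (cat.), t-BuOOH, salicylic acid (cat.), CH2Cl2, rt
Reagents that add atoms: selenium dioxide, O=[Se]=O; tert-butyl hydroperoxide, CC(C)(C)OO
Why: Riley-type allylic oxidation (ene reaction then [2,3] shift), in which selenium attacks C7 and hydrogen is taken from the more substituted end, where the C17 methyl is preferred over the hindered C9 methine; the side-chain alkene is deactivated by its allylic silyloxy group as in geranyl derivatives, so the C17 alcohol with the alkene back at C7–C8 is expected.

Step 18
Reactants: 32 silyl ether alcohol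
Product: 33 (13E)-labda-7,13-diene-15,17-diol
Conditions: Bu4NF, THF, rt
Reagents that add atoms: none
Why: Fluoride-induced cleavage of the TBDPS ether is standard and leaves the allylic alcohols, the alkenes and all stereocentres untouched.

Step 19
Reactants: 33 diol
Product: 34 (13E)-labda-7,13-diene-15,17-diyl diacetate (target)
Conditions: Ac2O, pyridine, DMAP (cat.), CH2Cl2, rt
Reagents that add atoms: acetic anhydride, CC(=O)OC(C)=O
Why: DMAP-catalysed acetylation of the two primary allylic alcohols should give the diacetate without involving any stereocentre.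

**Compound list**

1 | (R)-(−)-carvone | CC1=CC[C@@H](C(C)=C)CC1=O | starting material
2 | iodomethane | CI | starting material
3 | lithium cross-conjugated dienolate of 1 | CC1=CC[C@@H](C(C)=C)C=C1[O-].[Li+] | intermediate (not isolated)
4 | (5R)-2,6-dimethyl-5-(prop-1-en-2-yl)cyclohex-2-en-1-one (6-methylcarvone, C6 epimers) | CC1=CC[C@@H](C(C)=C)C(C)C1=O | intermediate
5 | tert-butyl bromoacetate | CC(C)(C)OC(=O)CBr | starting material
6 | lithium enolate of 4 | CC1=CC[C@@H](C(C)=C)C(C)=C1[O-].[Li+] | intermediate (not isolated)
7 | tert-butyl 2-[(1S,6S)-1,3-dimethyl-2-oxo-6-(prop-1-en-2-yl)cyclohex-3-en-1-yl]acetate | CC1=CC[C@@H](C(C)=C)[C@](C)(CC(=O)OC(C)(C)C)C1=O | intermediate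
8 | 2-[(1S,6S)-2-hydroxy-1,3-dimethyl-6-(prop-1-en-2-yl)cyclohex-3-en-1-yl]ethan-1-ol (carbinol epimers) | CC1=CC[C@@H](C(C)=C)[C@](C)(CCO)C1O | intermediate
9 | bis(dimethylsulfonium) ether of 8, dichloride | CC1=CC[C@@H](C(C)=C)[C@](C)(CCO[S+](C)C)C1O[S+](C)C.[Cl-].[Cl-] | intermediate (not isolated)
10 | 2-[(1S,6S)-1,3-dimethyl-2-oxo-6-(prop-1-en-2-yl)cyclohex-3-en-1-yl]acetaldehyde | CC1=CC[C@@H](C(C)=C)[C@](C)(CC=O)C1=O | intermediate
11 | chloro(methyl)aluminium alkoxide of 12 | CC1=CC[C@H]2C(=C)C[C@@H](O[Al](C)Cl)C[C@]2(C)C1=O | intermediate (not isolated)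
12 | (4aS,7R,8aS)-7-hydroxy-2,8a-dimethyl-5-methylidene-4a,5,6,7,8,8a-hexahydronaphthalen-1(4H)-one (trans-fused, 2β-OH) | CC1=CC[C@H]2C(=C)C[C@@H](O)C[C@]2(C)C1=O | intermediate
13 | O-ester of 12 with 1H-imidazole-1-carbothioic acid (2β-OC(=S)-imidazol-1-yl) | CC1=CC[C@H]2C(=C)C[C@@H](OC(=S)n3ccnc3)C[C@]2(C)C1=O | intermediate
14 | (4aS,8aS)-2,8a-dimethyl-5-methylidene-4a,5,6,7,8,8a-hexahydronaphthalen-1(4H)-one | CC1=CC[C@H]2C(=C)CCC[C@]2(C)C1=O | intermediate
15 | N′-alkyl octane-1-sulfonohydrazide (C4 carries CH3 and CH2NHNHSO2C8H17, C4 epimers) | CC1=CC[C@H]2C(C)(CNNS(=O)(=O)CCCCCCCC)CCC[C@]2(C)C1=O | intermediate (not isolated)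
16 | alkyl diazene (C4 carries CH3 and CH2N=NH) | CC1=CC[C@H]2C(C)(CN=N)CCC[C@]2(C)C1=O | intermediate (not isolated)
17 | (4aS,8aS)-2,5,5,8a-tetramethyl-4a,5,6,7,8,8a-hexahydronaphthalen-1(4H)-one | CC1=CC[C@H]2C(C)(C)CCC[C@]2(C)C1=O | intermediate
18 | tert-butyl(but-3-yn-1-yloxy)dimethylsilane | C#CCCO[Si](C)(C)C(C)(C)C | starting material
19 | dimethyl[(E)-4-(tert-butyldimethylsilyloxy)-2-methylbut-1-en-1-yl]alane | C/C(CCO[Si](C)(C)C(C)(C)C)=C\[Al](C)C | intermediate (not isolated)
20 | lithium butyl(dimethyl)[(E)-4-(tert-butyldimethylsilyloxy)-2-methylbut-1-en-1-yl]alanate | [Li+].CCCC[Al-](C)(C)/C=C(\C)CCO[Si](C)(C)C(C)(C)C | intermediate (not isolated)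
21 | (E)-5-[(tert-butyldimethylsilyl)oxy]-3-methylpent-2-en-1-ol | C/C(CCO[Si](C)(C)C(C)(C)C)=C\CO | intermediate
22 | (E)-1-[(tert-butyldiphenylsilyl)oxy]-5-[(tert-butyldimethylsilyl)oxy]-3-methylpent-2-ene | CC(C)(C)[Si](C)(C)OCC/C(C)=C/CO[Si](c1ccccc1)(c1ccccc1)C(C)(C)C | intermediate
23 | (E)-5-[(tert-butyldiphenylsilyl)oxy]-3-methylpent-3-en-1-ol | OCC/C(C)=C/CO[Si](c1ccccc1)(c1ccccc1)C(C)(C)C | intermediate
24 | (E)-tert-butyl[(5-iodo-3-methylpent-2-en-1-yl)oxy]diphenylsilane | ICC/C(C)=C/CO[Si](c1ccccc1)(c1ccccc1)C(C)(C)C | intermediate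
25 | (E)-[5-(tert-butyldiphenylsilyloxy)-3-methylpent-3-en-1-yl]lithium | [Li]CC/C(C)=C/CO[Si](c1ccccc1)(c1ccccc1)C(C)(C)C | intermediate (not isolated)
26 | (13E)-15-[(tert-butyldiphenylsilyl)oxy]labda-7,13-dien-9-ol (9β-OH, side chain α) | CC1=CC[C@H]2C(C)(C)CCC[C@]2(C)[C@]1(O)CC/C(C)=C/CO[Si](c1ccccc1)(c1ccccc1)C(C)(C)C | intermediate
27 | (13E)-15-[(tert-butyldiphenylsilyl)oxy]labda-8,13-dien-7-one | CC(C)(C)[Si](c1ccccc1)(c1ccccc1)OC/C=C(\C)CCC1=C(C)C(=O)C[C@H]2C(C)(C)CCC[C@]12C | intermediate
28 | (13E)-15-[(tert-butyldiphenylsilyl)oxy]labda-8,13-dien-7β-ol | CC(C)(C)[Si](c1ccccc1)(c1ccccc1)OC/C=C(\C)CCC1=C(C)[C@@H](O)C[C@H]2C(C)(C)CCC[C@]12C | intermediate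
29 | 7α-[1-(2-nitrophenylsulfonyl)hydrazin-1-yl] analogue of 28 | CC(C)(C)[Si](c1ccccc1)(c1ccccc1)OC/C=C(\C)CCC1=C(C)[C@H](N(N)S(=O)(=O)c3ccccc3[N+](=O)[O-])C[C@H]2C(C)(C)CCC[C@]12C | intermediate (not isolated)
30 | 7α-diazenyl analogue of 28 | CC(C)(C)[Si](c1ccccc1)(c1ccccc1)OC/C=C(\C)CCC1=C(C)[C@H](N=N)C[C@H]2C(C)(C)CCC[C@]12C | intermediate (not isolated)
31 | tert-butyl{[(13E)-labda-7,13-dien-15-yl]oxy}diphenylsilane | CC(C)(C)[Si](c1ccccc1)(c1ccccc1)OC/C=C(\C)CC[C@H]1C(C)=CC[C@H]2C(C)(C)CCC[C@]12C | intermediate
32 | (13E)-15-[(tert-butyldiphenylsilyl)oxy]labda-7,13-dien-17-ol | CC(C)(C)[Si](c1ccccc1)(c1ccccc1)OC/C=C(\C)CC[C@H]1C(CO)=CC[C@H]2C(C)(C)CCC[C@]12C | intermediate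
33 | (13E)-labda-7,13-diene-15,17-diol | OC/C=C(\C)CC[C@H]1C(CO)=CC[C@H]2C(C)(C)CCC[C@]12C | intermediate
34 | (13E)-labda-7,13-diene-15,17-diyl diacetate (5S,9R,10S) | CC(=O)OC/C=C(\C)CC[C@H]1C(COC(C)=O)=CC[C@H]2C(C)(C)CCC[C@]12C | target

**Step count and risks**

Total: 19 steps. Longest linear sequence: 15 steps (steps 1–8 and 13–19); steps 9–12 make the side chain.

Step 8 is the most exposed. The tertiary C4 radical may add to the enone of a second molecule or simply be reduced, and hydrogen atom transfer to the conjugated alkene may compete. The fallback sets out from 14 and uses cyclopropane hydrogenolysis in place of radical chemistry. Cyclopropanation with Et2Zn and CH2I2 in CH2Cl2 at 0 °C, which prefers the electron-rich exocyclic alkene, should give the spiro-cyclopropane enone F1. Hydrogenolysis over PtO2 in AcOH opens the least hindered cyclopropane bond to the gem-dimethyl group and also saturates C7–C8, giving the saturated ketone F2. IBX in DMSO at 70 °C, which would also re-oxidise any C9 alcohol, dehydrogenates on the only enolisable side and returns to 17.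

Step 16 is next. The Mitsunobu displacement at the hindered allylic C7 carbinol may be slow, and elimination to a diene may take over. The fallback sets out from 28 and replaces the diazene by a palladium hydride. Formylation with acetic formic anhydride and pyridine gives the 7β-formate F3. Heating F3 with Pd(OAc)2 and n-Bu3P in THF (zerovalent palladium formed in the flask) should ionise it anti to the formate, lose CO2 and transfer hydride from palladium on the α-face to the more substituted allyl terminus C9. This is a Tsuji-type hydrogenolysis of an allylic formate and returns to 31 with the same 9α-H.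

Step 17 is third. The ene attack of selenium may spread to the side-chain alkene or to C9–H and C6–H, and over-oxidation to the enal may occur. The fallback sets out from 31 and builds the C17–O bond through an epoxide. mCPBA with NaHCO3 in CH2Cl2 at 0 °C should epoxidise the ring alkene from the α-face in preference to the deactivated side-chain alkene, giving the 7α,8α-epoxide F4. Diethylaluminium 2,2,6,6-tetramethylpiperidide in toluene at 0 °C removes a C17 proton and opens the epoxide to the 8(17)-en-7α-ol F5. Catalytic Ph3SiOReO3 in Et2O then moves the hydroxyl by 1,3-transposition to the more substituted alkene, which returns to 32.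

**Further compounds**

F1 | step 8 | spiro-cyclopropane enone (C4 of 14 as spiro carbon of a cyclopropane) | CC1=CC[C@H]2C3(CC3)CCC[C@]2(C)C1=O
F2 | step 8 | (4aS,8aS)-2,5,5,8a-tetramethyloctahydronaphthalen-1(2H)-one (C8 epimers) | CC1CC[C@H]2C(C)(C)CCC[C@]2(C)C1=O
F3 | step 16 | (13E)-15-[(tert-butyldiphenylsilyl)oxy]labda-8,13-dien-7β-yl formate | CC(C)(C)[Si](c1ccccc1)(c1ccccc1)OC/C=C(\C)CCC1=C(C)[C@@H](OC=O)C[C@H]2C(C)(C)CCC[C@]12C
F4 | step 17 | (13E)-15-[(tert-butyldiphenylsilyl)oxy]-7α,8α-epoxylabd-13-ene | CC(C)(C)[Si](c1ccccc1)(c1ccccc1)OC/C=C(\C)CC[C@H]1[C@]3(C)O[C@@H]3C[C@H]2C(C)(C)CCC[C@]12C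
F5 | step 17 | (13E)-15-[(tert-butyldiphenylsilyl)oxy]labda-8(17),13-dien-7α-ol | CC(C)(C)[Si](c1ccccc1)(c1ccccc1)OC/C=C(\C)CC[C@H]1C(=C)[C@H](O)C[C@H]2C(C)(C)CCC[C@]12C
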